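**Retrosynthetic overview**
1. The cyclopentenone is made last, by benzilic-ester ring contraction of a 2-hydroxy-5-methoxy-1,4-benzoquinone that carries the decalin on C3.
2. That quinone comes from a tetramethoxyaryl decalin; the C8–CH2Ar bond and the C8 quaternary centre come from reductive benzylation of an ene-dione enolate.
3. The ene-dione is the Diels–Alder adduct of 2,5-dimethyl-1,4-benzoquinone (ring B; supplies the C5 and C8 methyls) with a 2-silyloxy-1,3-pentadiene (ring A; supplies the C4 methyl). A chiral Lewis acid differentiates the faces of the symmetric quinone.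
4. Ring order: ring B (quinone, from 2,5-xylenol) → ring A (Diels–Alder) → decalin tailoring (C10, C9, C6, Δ3) → arene oxidised to quinone → five-membered ring.

Assumption: the SMILES is taken as authoritative, so the CH2 linker sits on the quaternary carbon that is not adjacent to the ring fusion (C8 below). Decalin numbering: C1–C4 ring A, C5 (angular Me)/C10 (angular H) ring fusion, C6–C9 ring B; β = face of the C5 methyl.

**Step 1**
Reactants: 1, 2,5-dimethylphenol
Product: 2, 2,5-dimethyl-1,4-benzoquinone
Conditions: Fremy's salt, KH2PO4, H2O/acetone, 23 °C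
Reagents that add atoms: potassium nitrosodisulfonate, [K+].[K+].[O-]S(=O)(=O)N([O])S([O-])(=O)=O
Why: Teuber oxidation of a phenol with a free para position gives the p-quinone (dearomatisation of the feedstock).

**Step 2**
Reactants: 3, (E)-pent-3-en-2-one
Product: 4, (E)-2-(triisopropylsilyloxy)penta-1,3-diene
Conditions: TIPSOTf, Et3N, Et2O, 0 → 23 °C
Reagents that add atoms: TIPSOTf, CC(C)[Si](OS(=O)(=O)C(F)(F)F)(C(C)C)C(C)C
Why: Soft enolisation and O-silylation at the methyl ketone terminus gives the cross-conjugated 2-silyloxy diene with the E-propenyl geometry retained.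

**Step 3 (key step)**
Reactants: 2, 2,5-dimethyl-1,4-benzoquinone; 4, (E)-2-(triisopropylsilyloxy)penta-1,3-diene
Product: 5, (4aR,5R,8aS)-2,4a,5-trimethyl-7-(triisopropylsilyloxy)-4a,5,8,8a-tetrahydronaphthalene-1,4-dione (cis-fused; decalin numbering: 6,9-dione, Δ7, 2-OTIPS-Δ2, 4α-Me, 5β-Me, 10β-H)
Conditions: (S)-o-tolyl-CBS-oxazaborolidinium triflimide (20 mol %; use the antipode if the sense is opposite), CH2Cl2, −78 °C
Reagents that add atoms: none
Why: Catalytic enantioselective Diels–Alder on the C2h-symmetric quinone: the nucleophilic diene terminus C1 bonds to the unsubstituted quinone carbon and the CH(Me) terminus to the methyl-bearing carbon, endo addition gives the cis-fused adduct, and the catalyst's face selection fixes the C5 quaternary centre (with C10 and C4) in absolute terms.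

**Step 4**
Reactants: 6, 1,2,4,5-tetramethoxybenzene (3 equiv, excess recovered)
Product: 7, 2,3,5,6-tetramethoxybenzyl bromide
Conditions: (CH2O)n, 33% HBr/AcOH, AcOH, 23 °C
Reagents that add atoms: formaldehyde (as paraformaldehyde), C=O; hydrogen bromide, Br
Why: Electrophilic bromomethylation at one of the two equivalent free positions; excess arene suppresses bis-substitution and diarylmethane formation.

**Step 5**
Reactants: 5, cis-fused ene-dione; 7, 2,3,5,6-tetramethoxybenzyl bromide
Product: 8, trans-fused 6,9-dione: 4α,5β,8α-trimethyl-8β-(2,3,5,6-tetramethoxybenzyl)-2-(triisopropylsilyloxy)-Δ2, 10α-H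
Conditions: K-Selectride, THF, −78 °C; 7, DMPU, −78 → 0 °C; then NaOMe, MeOH, 40 °C
Reagents that add atoms: none
Why: Reductive alkylation: hydride adds 1,4 at the unsubstituted C7, the C8=C9 potassium enolate is benzylated on the convex β-face of the cis-fused bicycle (8β-CH2Ar, 8α-Me), and methoxide then epimerises C10 (α to the C9 ketone) to the more stable trans-decalin, as with 4-keto-5α-steroids.

**Step 6**
Reactants: 8, trans-fused 6,9-dione
Product: 9, C6 enol triflate (Δ6, 6-OTf) of 8, C9 ketone retained
Conditions: KHMDS, THF, −78 °C; PhNTf2, −78 → 0 °C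
Reagents that add atoms: N-phenyl-bis(trifluoromethanesulfonimide), O=S(=O)(N(c1ccccc1)S(=O)(=O)C(F)(F)F)C(F)(F)F
Why: Kinetic enolisation is possible only at the C7 methylene (C5 is quaternary; the C9 ketone can enolise only toward the hindered tertiary C10–H), and O-triflation both masks C6 and prepares its reductive removal; no stereocentre is touched.

**Step 7**
Reactants: 9, C6 enol triflate / C9 ketone
Product: 10, 9-methylene compound (C9=CH2), triflate and silyl enol ether retained
Conditions: Cp2TiMe2, PhMe, 70 °C, dark
Reagents that add atoms: dimethyltitanocene (Petasis reagent), C[Ti](C)(C1C=CC=C1)C1C=CC=C1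
Why: Titanium-methylidene carbonyl olefination of a hindered, enolisable ketone under non-basic conditions, so C10 is not disturbed and the triflate and silyl enol ether survive.

**Step 8**
Reactants: 10, 9-methylene enol triflate
Product: 11, 4α,5β,8α,9β-tetramethyl-8β-(2,3,5,6-tetramethoxybenzyl)-2-(triisopropylsilyloxy)-Δ2-octalin, 10α-H (ring B saturated)
Conditions: H2 (1 atm), PtO2, EtOAc, 23 °C
Reagents that add atoms: none
Why: Heterogeneous hydrogenation adds H2 to the exocyclic C9=CH2 from the α (equatorial) face because the β-face is blocked by the 1,3-diaxial C5 methyl, giving axial 9β-Me/9α-H, while the enol triflate undergoes Pt-mediated C–O hydrogenolysis and saturation to CH2–CH2; the hindered TIPS enol ether and the arene are left.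

**Step 9**
Reactants: 11, TIPS enol ether
Product: 12, ring-A enone: 4,5β,8α,9β-tetramethyl-8β-(2,3,5,6-tetramethoxybenzyl)-Δ3-octalin-2-one, 10α-H
Conditions: Pd(OAc)2, MeCN, 40 °C
Reagents that add atoms: none
Why: Saegusa–Ito oxidation: the Pd(II) enolate at C3 can β-hydride-eliminate only toward C4–H, so the C3=C4 bond bearing the C4 methyl forms regiospecifically (the C4 stereocentre is removed).

**Step 10**
Reactants: 12, ring-A enone
Product: 13, 4,5β,8α,9β-tetramethyl-8β-(2,3,5,6-tetramethoxybenzyl)-Δ3-octalin, 10α-H
Conditions: LiAlH4/AlCl3 (1:3), Et2O, 0 → 23 °C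
Reagents that add atoms: none
Why: Mixed-hydride (AlHCl2) deoxygenation of an enone: the allylic alkoxyalane ionises and hydride is delivered to the less hindered secondary terminus C2 rather than the neopentyl tertiary C4, retaining the trisubstituted Δ3 olefin (as in cholest-4-en-3-one → cholest-4-ene).

**Step 11**
Reactants: 13, tetramethoxyaryl decalin
Product: 14, 2,5-dimethoxy-3-(decalinylmethyl)-1,4-benzoquinone
Conditions: CAN, MeCN/H2O, 0 °C
Reagents that add atoms: water, O
Why: CAN oxidative demethylation of a para-dimethoxyarene to the p-quinone; either para pair gives the same 3-alkyl-2,5-dimethoxyquinone and the isolated trisubstituted olefin is untouched.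

**Step 12**
Reactants: 14, dimethoxyquinone
Product: 15, 2-hydroxy-5-methoxy-3-(decalinylmethyl)-1,4-benzoquinone
Conditions: KOH, MeOH/H2O, 23 °C; then 1 M HCl
Reagents that add atoms: hydroxide/water, O
Why: Addition–elimination (vinylogous ester saponification) occurs selectively at the methoxy group flanked by the alkyl substituent, which is twisted out of conjugation and most electrophilic; no stereocentre is involved.

**Step 13**
Reactants: 15, hydroxy-methoxyquinone
Product: 16, dysidenone A, methyl (1S,5R)-1-hydroxy-3-methoxy-4-oxo-5-{[(1R,2R,4aS,8aS)-1,2,4a,5-tetramethyl-1,2,3,4,4a,7,8,8a-octahydronaphthalen-2-yl]methyl}cyclopent-2-ene-1-carboxylate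
Conditions: Mg(OMe)2, MeOH, 60 °C; AcOH quench; preparative HPLC
Reagents that add atoms: methanol, CO
Why: Proposed new method: Mg(II) chelates the C1/C2 oxygens of the 1,2,4-triketo tautomer, methoxide adds at C2 and the C2–C3 bond migrates to C1 (benzilic-ester/α-ketol ring contraction; closest known types are the benzilic step of the Hooker oxidation and the Mg-promoted α-ketol contraction of hop α-acids), extruding C2 as CO2Me and creating C1'(OH) and C5'(H); C5' equilibrates α to the ketone, C1' forms without useful bias from the remote decalin, so 16 is separated from its diastereomers by HPLC and the others are re-equilibrated (retro-aldol/aldol) and recycled.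

**Compound list**
1 | 2,5-dimethylphenol | Cc1ccc(C)c(O)c1 | starting material
2 | 2,5-dimethyl-1,4-benzoquinone | CC1=CC(=O)C(C)=CC1=O | intermediate
3 | (E)-pent-3-en-2-one | C/C=C/C(C)=O | starting material
4 | (E)-2-(triisopropylsilyloxy)penta-1,3-diene | C=C(O[Si](C(C)C)(C(C)C)C(C)C)/C=C/C | intermediate
5 | cis-fused Diels–Alder adduct (4aR,5R,8aS) | CC1=CC(=O)[C@]2(C)[C@H](C)C=C(O[Si](C(C)C)(C(C)C)C(C)C)C[C@@H]2C1=O | intermediate
6 | 1,2,4,5-tetramethoxybenzene | COc1cc(OC)c(OC)cc1OC | starting material
7 | 2,3,5,6-tetramethoxybenzyl bromide | COc1cc(OC)c(OC)c(CBr)c1OC | intermediate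
8 | trans-fused 8β-benzyl 6,9-dione | COc1cc(OC)c(OC)c(C[C@@]2(C)CC(=O)[C@]3(C)[C@H](C)C=C(O[Si](C(C)C)(C(C)C)C(C)C)C[C@H]3C2=O)c1OC | intermediate
9 | C6 enol triflate, C9 ketone | COc1cc(OC)c(OC)c(C[C@@]2(C)C=C(OS(=O)(=O)C(F)(F)F)[C@]3(C)[C@H](C)C=C(O[Si](C(C)C)(C(C)C)C(C)C)C[C@H]3C2=O)c1OC | intermediate
10 | 9-methylene enol triflate | COc1cc(OC)c(OC)c(C[C@@]2(C)C=C(OS(=O)(=O)C(F)(F)F)[C@]3(C)[C@H](C)C=C(O[Si](C(C)C)(C(C)C)C(C)C)C[C@H]3C2=C)c1OC | intermediate
11 | 9β-methyl decalin, ring-A TIPS enol ether | COc1cc(OC)c(OC)c(C[C@@]2(C)CC[C@]3(C)[C@H](C)C=C(O[Si](C(C)C)(C(C)C)C(C)C)C[C@H]3[C@H]2C)c1OC | intermediate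
12 | ring-A Δ3-2-enone | COc1cc(OC)c(OC)c(C[C@@]2(C)CC[C@]3(C)C(C)=CC(=O)C[C@H]3[C@H]2C)c1OC | intermediate
13 | Δ3 tetramethoxybenzyl decalin | COc1cc(OC)c(OC)c(C[C@@]2(C)CC[C@]3(C)C(C)=CCC[C@H]3[C@H]2C)c1OC | intermediate
14 | 3-alkyl-2,5-dimethoxy-1,4-benzoquinone | COC1=CC(=O)C(OC)=C(C[C@@]2(C)CC[C@]3(C)C(C)=CCC[C@H]3[C@H]2C)C1=O | intermediate
15 | 3-alkyl-2-hydroxy-5-methoxy-1,4-benzoquinone | COC1=CC(=O)C(O)=C(C[C@@]2(C)CC[C@]3(C)C(C)=CCC[C@H]3[C@H]2C)C1=O | intermediate
16 | dysidenone A | COC(=O)[C@]1(O)C=C(OC)C(=O)[C@@H]1C[C@@]1(C)CC[C@]2(C)C(C)=CCC[C@H]2[C@H]1C | target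

**Totals**
Total steps: 13. Longest linear sequence: 11 (steps 1, 3, 5–13).

**Three steps most likely to fail**
1. Step 3. The chiral Lewis acid may give low ee or reverse the orientation (diene C1 to the methyl-bearing carbon). Fallback: run the cycloaddition thermally (PhMe, 60–80 °C, substrate-controlled orientation) to racemic 5 and set absolute configuration by resolution instead of catalysis: Luche reduction at C9, lipase-catalysed kinetic acylation of the allylic alcohol, then MnO2 re-oxidation.
2. Step 5. Enolate proton transfer to the C6 ketone, slow SN2 with the di-ortho-substituted benzyl bromide, or poor facial selectivity could defeat it. Fallback: trap the C8=C9 enolate as its 2,3,5,6-tetramethoxybenzyl enol carbonate and form the quaternary centre by Pd(0)-catalysed decarboxylative benzylation (π-benzyl/enolate ion pair) in place of intermolecular SN2.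
3. Step 13. The ring contraction is unproven under these conditions and gives no control at C1'. Fallback: make the head first by the same contraction on simple 2-hydroxy-5-methoxy-1,4-benzoquinone, resolve methyl 1-hydroxy-3-methoxy-4-oxocyclopent-2-ene-1-carboxylate, and join it to a C8-formyl decalin by aldol condensation and conjugate reduction, so that C5' is set under control of the resident C1' centre.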